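Millimolar per hour is the unit I read these runs in, not percent of the charge.

| setting | larch | birch | oak | north-west | west |
|---|---|---|---|---|---|
| solid substrate | 11 mM | 13 mM | 16 mM | 10 mM | 20 mM |
| reagent | 1.2 equiv | 1.2 equiv | 1.2 equiv | 1.20 equiv | 1.20 equiv |
| temperature | 55 °C | 66 °C | 55 °C | 60 °C | 60 °C |
| remark | run made earlier | run made earlier | run made earlier |  |  |
| time |  |  |  | 15 h | 50 h |

| run | time / h | target / % |
|---|---|---|
| larch | 1.33 | 2 |
| larch | 2.50 | 7 |
| larch | 4.00 | 7 |
| larch | 8.00 | 17 |
| larch | 15.0 | 41 |
| birch | 3.00 | 4 |
| birch | 6.00 | 14 |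
| birch | 10.0 | 19 |
| birch | 12.0 | 21 |
| birch | 15.0 | 31 |
| oak | 1.33 | 1 |
| oak | 4.00 | 5 |
| oak | 8.00 | 17 |
| oak | 10.0 | 12 |
| oak | 15.0 | 30 |

(scatter of a reading: 2 percentage points)

- at the start none of the solid substrate is in solution
- what has only dissolved of solid substrate counts as not reacted
- a reading or a percentage of target counts all its forms, free or not
- where the amount of solid substrate changes, what is given in equivalents or mol% on it follows

- which one finishes higher in amount of target, in percent of the solid substrate charged ("neither" within 2 percentage points) (north-west / west / neither)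
- amount of target at the end, in percent of the solid substrate charged, north-west
- amount of target at the end, in percent of the solid substrate charged, west

At 15.0 h, larch holds 4.51 mM of target and oak 4.80 mM at the same temperature, though oak was charged with 16 mM against 11 mM. Birch, hotter at 66 °C, holds 4.03 mM. So I treat the output as independent of loading (apparent zero order). Oak gives my upper bound, 0.320 mM h⁻¹, and birch my lower, 0.269 mM h⁻¹. Pooling the three readings tightens this to 0.296 mM h⁻¹, my feed rate: mM of target made per hour while solid substrate remains. A flask then turns over this share of its charge: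

share = feed rate × time / [solid substrate] charged

North-west: 40.3% to 48.0%, pooled 44.5%

West: 67.2% to 80.0%, pooled 74.1%

West's lower bound stands above north-west's upper bound, so I commit to west.

The forecast also says west, with 41% for north-west and 68% for west, reading the runs as "a saturated solution feeding a roughly zero-order reaction". Both figures sit inside my brackets, and its west figure lies below my pooled one.

The flask gives west: 37.7% for north-west and 73.8% for west. West lands on my pooled figure. North-west falls under my lower bound by 2.6 percentage points, against a scatter of 2 points per reading.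

    solid product ⇌ target, rate k1*(cs1 - [target]) while solid is left; crystals form when [target] > cs1 (solubility = 0.140 mM, k = 0.0360 min⁻¹)
    2 dissolved substrate → side product (k = 2.20 L mol⁻¹ min⁻¹, Ea = 61.0 kJ mol⁻¹)
    solid substrate ⇌ dissolved substrate, rate k3*(cs3 - [dissolved substrate]) while solid is left; crystals form when [dissolved substrate] > cs3 (solubility = 2.10 mM, k = 0.00290 min⁻¹)
    target ⇌ isomer of the product (K = 3.60, k = 8.10 × 10⁻⁴ min⁻¹, Ea = 104 kJ mol⁻¹, ΔH = 6.00 kJ mol⁻¹)
    dissolved substrate + reagent ⇌ target (K = 87.0 L mol⁻¹, k = 26.0 L mol⁻¹ min⁻¹, Ea = 55.0 kJ mol⁻¹, ΔH = −37.0 kJ mol⁻¹)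
    (constants at 60 °C)

West's own feed rate works out at 0.295 mM h⁻¹, against my 0.296 mM h⁻¹, and the flask still holds 18.4% as solid substrate at the end. West climbs this far because so little target dissolves: with that taken away, the same flask ends at 7.27% instead of 73.8%.

On west repeated with 80 mM of solid substrate, the feed rate gives 18.5%. The computed flask gives 21.6%, with 77.6% still solid substrate.

The numbers in the tables are calculated for an exercise.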